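The earlier runs and the new flask stem from a simulated flask for substances that don't exist, noise included.

Late in Tuesday's run the product stops growing. Left-handed and right-handed product together stand at 30.9 % of the charge at 2.00 h and 31.7 % at 2.50 h. That last figure is 0.0634 M, although 0.220 M of solid reagent went in and substrate remains.

- Tuesday's: left-handed substrate 0.10 M; right-handed substrate 0.10 M; solid reagent 2.2 equiv; racemization catalyst 0.1 mol%; impurity 26 µM; run made earlier
- flask: left-handed substrate 0.050 M; solid reagent 2.20 equiv; racemization catalyst 0.1 mol%; impurity 26 µM; right-handed substrate 0.050 M; time 8.0 h

- Tuesday's (time / h: left-handed product / %, right-handed product / %, left-handed substrate / %): 0.333: 5.1, 1.2, 45.0; 0.667: 9.5, 3.0, 43.6; 1.00: 15.6, 3.0, 39.2; 1.33: 21.7, 6.5, 37.0; 1.50: 25.0, 2.7, 35.1; 2.00: 25.6, 5.3, 34.0; 2.50: 26.7, 5.0, 33.8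

(readings scatter by 1 percentage point)

- partner is single-handed; left-handed substrate and right-handed substrate are mirror images of each other, charged as a racemate, each of them at the stated concentration
- given per volume of solution although it is solid: solid reagent
- at the start none of the solid reagent is in solution
- an excess is below zero if the other one leads
- no earlier run changes the charge of racemization catalyst; that part of a forecast is a guess
- the handed part of partner does not stay in what it makes, so the products of the two hands are mirror images too

- excess of left-handed product over right-handed product in the product at 10 min
- excess of left-handed product over right-handed product in the product at 8.0 h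
- part of the left-handed substrate and right-handed substrate charged together that has reacted at 8.0 h

The new flask can be built up one process at a time. With the main step alone, partner plus substrate, the new flask holds 0.110 M of reagent, more than the 0.100 M of the two substrates. Substrate is then the limiting reagent and 100 per cent reacts.

Tuesday's stall calls for a second process, supposed here: a loss that removes partner without touching substrate. If the new flask kept Tuesday's share of reagent ending in product, 28.8 %, it would reach 31.7 %. But capture is taken as first order in substrate and the loss as independent of it, so the ratio of partner captured to partner lost should scale with [substrate]. Tuesday's ratio, divided by its mean [substrate] of 0.168 M, gives 2.41 L mol⁻¹, the capture coefficient: partner captured per partner lost, per unit of [substrate].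

At the full 0.100 M this coefficient gives 0.0213 M of product in the new flask. The small correction is that substrate falls meanwhile, so its mean is 0.0893 M, and the reckoned conversion drops to 19.5 %.

Racemization comes last. Tuesday's left-handed substrate reading of 33.8 % lies close to the 34.1 % that an equal split of the unreacted part gives, so the hands are counted together. The excess read at that time, 68.5 %, is carried to both asked times as a scattered reading.

The forecast differs from this reckoning, with an excess of 66 % (56 % to 74 %) at 10 min, an excess of 62 % (48 % to 70 %) at 8.0 h and 40 % (27 % to 63 %) reacted, noting that “The cause of the stall is unknown”.

The new flask gives 63.9 % at 10 min, 62.3 % at 8.0 h and 20.3 % reacted.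

    partner + left-handed substrate → left-handed product (k = 0.0132 L mol⁻¹ s⁻¹)
    partner + right-handed substrate → right-handed product (k = 0.00286 L mol⁻¹ s⁻¹)
    left-handed substrate + racemization catalyst ⇌ right-handed substrate + racemization catalyst, rate k3*[racemization catalyst]*[left-handed substrate] forward; the back reaction follows from the equilibrium constant (k = 17.6 L mol⁻¹ s⁻¹)
    racemization catalyst + impurity → spent catalyst (k = 1000 L mol⁻¹ s⁻¹)
    partner → decomposed reagent (k = 0.00310 s⁻¹)
    solid reagent ⇌ partner, rate k6*(cs6 - [partner]) while solid is left; crystals form when [partner] > cs6 (solubility = 36.0 mM, k = 0.00129 s⁻¹)

In the new flask, decomposed reagent stands at 0.0897 M after 8.00 h, against 0.0203 M of substrate reacted. The neighbour flask with 5.50 equiv of solid reagent holds 0.275 M of it. Reckoned as before, first at the full 0.100 M to 0.0533 M of product, then at the mean 0.0733 M, the coefficient 2.41 L mol⁻¹ gives 41.3 %, and that neighbour flask reaches 44.0 %.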